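Unprimed atoms belong to the quinolinone fused to the gem-dimethylpyran (ring A), primed atoms to the quinolinone fused to the second pyran (ring B); Ca (on CMe2) and Cb (on O4' and C3) are the ring-fusion CH groups, Cc is the CH bearing the side chain. The target is cut at Cb–O4', Ca–Cb and O4–CMe2. Because Cb is an aldehyde-level carbon between C3 and O4', and Ca–CMe2 a latent prenyl alkene, dehydrative union of a 3-formyl-4-hydroxyquinolinone with the enol OH of a Cc-stereodefined, isobutenyl-bearing quinolinone and intramolecular oxa-Diels–Alder addition across O4=C4–C3=Cb close rings A and B and set Ca and Cb in one operation. The precursor carries its ketone as a dithiolane.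

Key step: step 5

Remarks on the chemistry (assumptions)
- Configuration: the target is Cc = R, Ca = R, Cb = S, that is Ha and Hb cis (cis-fused pyrans) and Ha trans to Hc. The Michael adduct must therefore be R at Cc. No structural correction was needed.
- Precursor design: a free 2-oxopropyl group on Cc is 1,5-related to O4'–H, so the Michael adduct 3 should sit largely as a warfarin-type cyclic hemiketal. Under dehydrating acid this would close to a 4H-pyran and consume the hydroxyl needed for the key step, and it can racemise by retro-Michael cleavage. The ketone is therefore carried through the key step as a 1,3-dithiolane (same carbon skeleton).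
- Only a weak Brønsted acid is used in the key step, because strong acid would add O4'–H across the prenyl-type alkene.
- All conditions are proposals to be optimised.

Step 1
Reactants: 1 4-hydroxy-1-methylquinolin-2(1H)-one; 2 (3E)-6-methylhepta-3,5-dien-2-one
Product: 3 4-hydroxy-1-methyl-3-[(4R)-6-methyl-2-oxohept-5-en-4-yl]quinolin-2(1H)-one (in equilibrium with its cyclic hemiketal)
Conditions: (1R,2R)-1,2-diphenylethane-1,2-diamine (10 mol %), AcOH, THF, rt; recrystallisation
Reagents that add atoms: none
Why: Primary-amine (iminium-ion) catalysed Michael addition of a cyclic vinylogous acid to an enone, as in the enantioselective warfarin synthesis; C3 of 1 attacks the β-carbon of the dienone iminium ion (the δ,δ-dimethyl terminus disfavours 1,6-addition) on the face left open by the hydrogen-bonded diamine, the R,R catalyst being expected to give the R adduct by analogy with the benzylideneacetone case (the S,S catalyst is the alternative if the sense is reversed), and crystallisation should upgrade the enantiomeric purity.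

Step 2
Reactants: 3 4-hydroxy-1-methyl-3-[(4R)-6-methyl-2-oxohept-5-en-4-yl]quinolin-2(1H)-one
Product: 4 4-hydroxy-1-methyl-3-[(2R)-4-methyl-1-(2-methyl-1,3-dithiolan-2-yl)pent-3-en-2-yl]quinolin-2(1H)-one
Conditions: HS(CH2)2SH (1.5 equiv), BF3·OEt2 (0.3 equiv), CH2Cl2, −20 → 0 °C
Reagents that add atoms: ethane-1,2-dithiol, SCCS
Why: Lewis-acid-catalysed dithioketalisation: the dithiol captures the oxocarbenium ion formed from the hemiketal (or the activated open ketone) and the dithiolane with a free O4'–H is the thermodynamic product, while the low temperature should spare the trisubstituted alkene and the Cc stereocentre, which is not α to the carbonyl.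

Step 3
Reactants: 1 4-hydroxy-1-methylquinolin-2(1H)-one; 5 N,N-dimethylformamide dimethyl acetal
Product: 6 3-[(dimethylamino)methylidene]-1-methylquinoline-2,4(1H,3H)-dione
Conditions: PhMe, 80 °C
Reagents that add atoms: none
Why: Aminomethylenation of a cyclic 1,3-dicarbonyl compound with an amide acetal: the nucleophilic C3 attacks the methoxy-iminium ion and methanol is lost to give the push–pull enaminone.

Step 4
Reactants: 6 3-[(dimethylamino)methylidene]-1-methylquinoline-2,4(1H,3H)-dione
Product: 7 3-formyl-4-hydroxy-1-methylquinolin-2(1H)-one
Conditions: 2 M aq. HCl, THF, 40 °C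
Reagents that add atoms: water, O
Why: Acid hydrolysis of a vinylogous amide: water adds to the iminium carbon of the protonated enaminone and dimethylamine leaves as its ammonium salt, giving the strongly hydrogen-bonded formyl/hydroxymethylene tautomer.

Step 5
Reactants: 7 3-formyl-4-hydroxy-1-methylquinolin-2(1H)-one; 4 4-hydroxy-1-methyl-3-[(2R)-4-methyl-1-(2-methyl-1,3-dithiolan-2-yl)pent-3-en-2-yl]quinolin-2(1H)-one
Product: 9 cis-fused pentacyclic dithiolane (target skeleton with a (2-methyl-1,3-dithiolan-2-yl)methyl group on Cc; Ca R, Cb S, Cc R), via aryloxymethylene-dione 8 (not isolated)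
Conditions: (PhO)2P(O)OH (10 mol %), 4 Å MS, PhMe, 60 → 90 °C
Reagents that add atoms: none
Why: Proposed new method: the phosphoric acid catalyses addition of O4'–H of 4 to the formyl (hydroxymethylene) carbon of 7 and loss of water into the sieves, giving the aryloxymethylene-dione 8, a 1-oxadiene O4=C4–C3=Cb that stays electrophilic because O4' is a poor, vinylogous-ester donor; hydrogen-bonded or protonated 8 should then undergo an asynchronous inverse-demand intramolecular oxa-Diels–Alder reaction in which Cb bonds to Ca while O4 captures the positive charge developing at CMe2 (a stepwise Prins-type variant converges on the same product). The closest known reaction types are the acid-mediated union of salicylaldehydes with alkenols through alkoxy o-quinone methides and the domino Knoevenagel/hetero-Diels–Alder reaction of cyclic 1,3-dicarbonyl compounds; new here is an enol hydroxyl as the condensing partner and a vinylogous anhydride as the heterodiene. Ring B closes by Cb–Ca bond formation in a 6-exo manner onto the trisubstituted alkene, and ring A closes by O4–CMe2 bond formation as the second terminus of the [4+2] event. Ca is set by Cc through allylic 1,3-strain: Hc eclipses the alkene plane beside its Z-methyl group, so the diene, tied to C3' through O4', reaches the alkene face opposite the dithiolanylmethyl group and Ha ends trans to Hc; Cb is set relative to Ca by the cis-annulated transition structure that the four-atom tether with its planar O4'–C4'=C3' segment should enforce, as in related benzo-tethered hetero-Diels–Alder reactions. The step needs O- rather than C-condensation (C3' is fully substituted), the ketonic C4=O rather than the amide C2=O as the diene oxygen (it is the more electrophilic carbonyl and leaves the 2-quinolone intact) and no competing ring closure of O4'–H onto the alkene or the side chain (weak acid; ketone masked as dithiolane).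

Step 6
Reactants: 9 cis-fused pentacyclic dithiolane
Product: 10 pentacyclic methyl ketone (target skeleton with a 2-oxopropyl group on Cc; Ca R, Cb S, Cc R)
Conditions: MeI, CaCO3, MeCN–H2O (9:1), 50 °C
Reagents that add atoms: water, O
Why: Alkylative hydrolysis of a dithioketal: S-methylation, ring opening to a thionium ion and capture by water release the ketone under buffered, non-oxidising conditions that should not ionise the Cb–O4' bond or touch the three stereocentres.

Step 7
Reactants: 10 pentacyclic methyl ketone
Product: 11 target, pentacycle with a 2-hydroxy-2-methylpropyl group on Cc (Ca R, Cb S, Cc R)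
Conditions: MeMgBr, CeCl3, THF, −78 → 0 °C; then H2O
Reagents that add atoms: methylmagnesium bromide, C[Mg]Br
Why: Organocerium 1,2-addition of a methyl group to the methyl ketone: the cerium reagent suppresses enolisation and does not attack the two 4-alkoxy-2-quinolone lactams, and no stereocentre is formed or disturbed.

Compound list
1 | 4-hydroxy-1-methylquinolin-2(1H)-one | Cn1c(=O)cc(O)c2ccccc21 | starting material
2 | (3E)-6-methylhepta-3,5-dien-2-one | CC(=O)/C=C/C=C(C)C | starting material
3 | 4-hydroxy-1-methyl-3-[(4R)-6-methyl-2-oxohept-5-en-4-yl]quinolin-2(1H)-one | Cn1c(=O)c(c(O)c2ccccc21)[C@@H](C=C(C)C)CC(C)=O | intermediate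
4 | 4-hydroxy-1-methyl-3-[(2R)-4-methyl-1-(2-methyl-1,3-dithiolan-2-yl)pent-3-en-2-yl]quinolin-2(1H)-one | Cn1c(=O)c(c(O)c2ccccc21)[C@@H](C=C(C)C)CC1(C)SCCS1 | intermediate
5 | N,N-dimethylformamide dimethyl acetal | COC(OC)N(C)C | starting material
6 | 3-[(dimethylamino)methylidene]-1-methylquinoline-2,4(1H,3H)-dione | CN(C)C=C1C(=O)c2ccccc2N(C)C1=O | intermediate
7 | 3-formyl-4-hydroxy-1-methylquinolin-2(1H)-one | Cn1c(=O)c(C=O)c(O)c2ccccc21 | intermediate
8 | 1-methyl-3-{[(1-methyl-3-[(2R)-4-methyl-1-(2-methyl-1,3-dithiolan-2-yl)pent-3-en-2-yl]-2-oxo-1,2-dihydroquinolin-4-yl)oxy]methylidene}quinoline-2,4(1H,3H)-dione (exocyclic alkene geometry mobile) | CN1C(=O)C(=COc3c([C@@H](C=C(C)C)CC4(C)SCCS4)c(=O)n(C)c4ccccc34)C(=O)c2ccccc21 | intermediate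
9 | pentacyclic dithiolane: two N-methylquinolin-2-ones, ring A (O4–CMe2–Ca–Cb–C3=C4) cis-fused along Ca–Cb to ring B (O4'–Cb–Ca–Cc–C3'=C4'), (2-methyl-1,3-dithiolan-2-yl)methyl on Cc; Ca R, Cb S, Cc R | Cn1c(=O)c2c(c3ccccc31)OC(C)(C)[C@H]1[C@@H]2Oc2c(c(=O)n(C)c3ccccc23)[C@@H]1CC4(C)SCCS4 | intermediate
10 | pentacyclic methyl ketone: same ring system, 2-oxopropyl on Cc; Ca R, Cb S, Cc R | Cn1c(=O)c2c(c3ccccc31)OC(C)(C)[C@H]1[C@@H]2Oc2c(c(=O)n(C)c3ccccc23)[C@@H]1CC(C)=O | intermediate
11 | CNP0202276.1: same ring system, 2-hydroxy-2-methylpropyl on Cc; Ca R, Cb S, Cc R | Cn1c(=O)c2c(c3ccccc31)OC(C)(C)[C@H]1[C@@H]2Oc2c(c(=O)n(C)c3ccccc23)[C@@H]1CC(C)(C)O | target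

Total step count: 7. Longest linear sequence: 5 steps (steps 1, 2, 5, 6, 7; the branch through steps 3 and 4 is equally long).

Steps most likely to fail

Step 5. The dehydrative O-condensation may not outrun acid-promoted addition of O4'–H across the trisubstituted alkene, or the cycloaddition may engage the amide carbonyl or take the trans-fused or Cc-mismatched mode. The fallback uses the known intermolecular inverse-demand hetero-Diels–Alder reaction between a 3-alkylidene-quinoline-2,4-dione and a 2H-pyranoquinolinone alkene, and gives up the catalytic control of Cc. It sets out from 1: Knoevenagel condensation with 3-methylbut-2-enal (pyridine, reflux) followed by 6π-electrocyclisation should give N-methylflindersine F1. On heating (1,2-dichlorobenzene, about 180 °C) this opens reversibly to the dienone 1-methyl-3-(3-methylbut-2-en-1-ylidene)quinoline-2,4(1H,3H)-dione F2, whose O4'=C4'–C3'=Cc oxadiene should add across the Ca=Cb bond of a second molecule of F1 (Cc to Ca, O4' to Cb, cis fusion fixed by the cyclic cis-alkene). The isobutenyl pentacycle F3 would be separated from isomeric dimers as the racemate with Ha trans to Hc and resolved on a chiral stationary phase. Mukaiyama hydration of its side-chain alkene (Co(acac)2, PhSiH3, O2, iPrOH) then places the hydroxyl on the tertiary carbon, and the fallback comes back to the route at 11.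

Step 2. Lewis-acid-promoted addition of O4'–H or of the thiol across the alkene may compete with thioketalisation of a ketone that is held as a hemiketal. The fallback protects the enol oxygen first, which locks the open chain and removes the internal nucleophile. It sets out from 3: acetylation (Ac2O, pyridine, 0 °C) should give the open-chain enol acetate 1-methyl-3-[(4R)-6-methyl-2-oxohept-5-en-4-yl]-2-oxo-1,2-dihydroquinolin-4-yl acetate F4. Its free ketone is thioketalised (HS(CH2)2SH, BF3·OEt2, CH2Cl2, −20 °C) to the acetylated dithiolane F5, and methanolysis (K2CO3, MeOH, 0 °C) removes the acetyl group, coming back to the route at 4.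

Step 1. Enantioface discrimination of the dienone iminium ion may be insufficient with an alkenyl in place of an aryl β-substituent. The fallback replaces asymmetric catalysis by resolution. It sets out from 1 and 2: an uncatalysed or base-mediated Michael addition (Et3N, H2O–dioxane, 80 °C) should give the racemic Michael adduct F6, which is separated by preparative chromatography on a chiral stationary phase, the R enantiomer coming back to the route at 3.

Further compounds
F1 | step 5 | N-methylflindersine (2,2,6-trimethyl-2,6-dihydro-5H-pyrano[3,2-c]quinolin-5-one) | Cn1c(=O)c2c(c3ccccc31)OC(C)(C)C=C2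
F2 | step 5 | 1-methyl-3-(3-methylbut-2-en-1-ylidene)quinoline-2,4(1H,3H)-dione | CN1C(=O)C(=CC=C(C)C)C(=O)c2ccccc21
F3 | step 5 | pentacycle of the target ring system with a 2-methylprop-1-enyl group on Cc (Ca R, Cb S, Cc R after resolution) | Cn1c(=O)c2c(c3ccccc31)OC(C)(C)[C@H]1[C@@H]2Oc2c(c(=O)n(C)c3ccccc23)[C@@H]1C=C(C)C
F4 | step 2 | 1-methyl-3-[(4R)-6-methyl-2-oxohept-5-en-4-yl]-2-oxo-1,2-dihydroquinolin-4-yl acetate | Cn1c(=O)c(c(OC(C)=O)c2ccccc21)[C@@H](C=C(C)C)CC(C)=O
F5 | step 2 | 1-methyl-3-[(2R)-4-methyl-1-(2-methyl-1,3-dithiolan-2-yl)pent-3-en-2-yl]-2-oxo-1,2-dihydroquinolin-4-yl acetate | Cn1c(=O)c(c(OC(C)=O)c2ccccc21)[C@@H](C=C(C)C)CC3(C)SCCS3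
F6 | step 1 | racemic 4-hydroxy-1-methyl-3-(6-methyl-2-oxohept-5-en-4-yl)quinolin-2(1H)-one | Cn1c(=O)c(c(O)c2ccccc21)C(C=C(C)C)CC(C)=O
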